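# Proposed total synthesis of quercetin 3,4'-bissulfate by Friedel–Crafts closure of ring C at C4–C4a

## Analysis of the target

The target is a flavonol: a 2-aryl-4H-chromen-4-one in which ring A (C4a, C5 to C8, C8a, with hydroxyls on C5 and C7) is fused to the γ-pyranone ring C (O1, C2, C3, C4), and the catechol ring B sits on C2. It has no stereocentre and is essentially flat, so the whole problem is regiochemical: five oxygens (O3, O5, O7, O3', O4') must end up in two different states. The two sulfate monoesters, and above all the enolic one on O3, are lost under acid and turn the molecule into a polar dianion. Once they are in place, only neutral, non-hydrolytic chemistry may follow. Direct sulfation of the free pentaol cannot be expected to pick O3 and O4' cleanly, so these two oxygens must carry a label of their own from the start, and that label has to survive the ring construction. The strategy rests on C4a: it lies between C8a (bearing O1) and C5 (bearing O5) and is para to C7 (bearing O7), so it is the ring carbon of a phloroglucinol triether and the most nucleophilic position of ring A. In a 3,5-dioxygenated aryl ether the two carbons ortho to the ether oxygen are equivalent, so C4–C4a can be made by acylation without any regiochemical question. What is left, O1–C2(ring B)=C3(O)–C4O2H, is an aryl enol ether of a ring B β-keto acid whose α-oxygen can come from a glycolate, so O3 enters already protected.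

## Retrosynthetic reasoning

**Benzyl C–O bonds on O3', O5 and O7 (18 to 17).** These three bonds are cut last in the forward direction. Target 18 is then released from tribenzyl ether 17 by hydrogenolysis, a neutral reaction that leaves the two C–O–S links alone. Benzyl is chosen for the three persistent positions because it is the common phenol protection that comes off without acid, base or fluoride.

**O–S bonds on O3 and O4' (17 to 16).** In diol 16 the only free hydroxyls are those on O3 and O4', so the sulfation needs no selectivity at all; it only has to go to completion at both sites.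

**Allyl C–O bonds on O3 and O4' (16 to 15).** The second label is allyl. It is removed by zerovalent palladium and an amine scavenger without touching benzyl ethers, and it tolerates the bases, the oxidant and the acid anhydride used before. This gives diallyl flavone 15.

**C4–C4a (15 to 13 via 14).** This is the ring-closing disconnection. It is placed here because the carbon to be attacked is the most electron-rich one of ring A and because symmetry removes the regiochemical question. Cutting O1–C2 instead would require an intermolecular acylation of ring A by a hindered acid, followed by a separate ring closure. What is gained is a flavone in which all five oxygens are already differentiated. The forward reaction has to turn acid 13 into an acylating species, mixed anhydride 14, under conditions mild enough for allyl and benzyl ethers and for the enol ether.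

**O1–C2 and the ester (13 to 12 to 11 + 10).** Acid 13 comes from ethyl ester 12 by saponification. In 12 the vinylic C–O bond to ring A is cut: C2 is the β-carbon of an acrylate and becomes electrophilic when it bears a leaving group, so enol tosylate 11 and phenol 10 are the partners in an addition–elimination. Phenol 10 is the dibenzyl ether of phloroglucinol 9.

**Enol O–S bond (11 to 8).** Tosylate 11 is the O-sulfonylated enol of β-keto ester 8.

**C2–C3 (8 to 7 to 6 + 4).** A direct ester condensation at the acid oxidation level would pit a slow, electron-rich ring B benzoate against self-condensation and [2,3]-Wittig shift of the α-allyloxy ester enolate. The bond is therefore made at the aldehyde level, where addition at −78 °C is fast: aldol 7 from ester 6 and aldehyde 4, then oxidation to 8.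

**Ether bonds of the building blocks (4 to 3 to 1 + 2; 6 to 5 + 2).** Aldehyde 4 comes from 3,4-dihydroxybenzaldehyde 1 by allylation of the more acidic 4-hydroxyl with allyl bromide 2 to give 3, then benzylation. Ester 6 is the allyl ether of ethyl glycolate 5.

## Alternatives that were turned down

**Alternative 1:** This cuts O1–C2 and leaves C3 as a carbon–iodine bond.
- Key step: ynone A1, 3-[3-(benzyloxy)-4-(triisopropylsilyloxy)phenyl]-1-[2,4,6-tris(benzyloxy)phenyl]prop-2-yn-1-one, is treated with ICl. The alkyne is activated as an iodonium, one of the two equivalent ortho benzyloxy oxygens attacks the aryl-bearing alkyne carbon in a 6-endo-dig closure, and chloride removes the benzyl group from the oxonium ion. The product is 3-iodoflavone A2.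
- For: A1 is assembled convergently in one C–C bond formation, iodocyclisation of ortho-alkoxyaryl ynones is an established chromone synthesis, and the symmetric ring A again removes regiochemistry.
- Against: C3 arrives as iodide, not oxygen. The C–I bond, flanked by the C4 carbonyl and the C2 aryl group, must then be exchanged for C–O by a metal-mediated hydroxylation or a borylation–oxidation, where protodeiodination competes. ICl is also an aromatic iodinating agent, and ring A of A1 still carries three ether oxygens.
- Comparison: the ring closure A1 to A2 is at least as reliable as the chosen one, and A1 is easier to make than the tetrasubstituted enol ether 12. The chosen route offers in exchange a C3 oxygen that is present and correctly labelled before ring closure, so that only three functional-group steps follow the flavone.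

**Alternative 2:** This cuts C3–C4.
- Key step: dialdehyde A3, 2-[3-(benzyloxy)-4-(methoxymethoxy)phenyl]-2-[3,5-bis(benzyloxy)-2-formylphenoxy]acetaldehyde, is reduced by SmI2 (divalent samarium). The ketyl of the aryl aldehyde adds to the aliphatic aldehyde and closes ring C as the 2,3-trans-3,4-cis flavan-3,4-diol A4.
- For: both O3 and O4 are set in the C–C bond-forming step under neutral conditions, and the closure does not depend on the nucleophilicity of ring A. On these two points it is stronger than the chosen route.
- Against: three stereocentres are created that the flat target does not have. Two oxidations to the 3,4-dione and its tautomerisation are needed afterwards. A3 carries an α-aryloxy aldehyde that is enolisable at a doubly activated C–H and is prone to reductive C–O cleavage by SmI2, which would break the ether that is to become O1–C2.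
- Comparison: longer and redox-wasteful. The chosen route reaches the flavone oxidation level directly in the ring closure.

**Alternative 3:** This builds ring A on a preformed γ-pyranone.
- Key step: diazoketone A5, 2-diazo-1-{6-[3-(benzyloxy)-4-(methoxymethoxy)phenyl]-5-(methoxymethoxy)-4-oxo-4H-pyran-2-yl}ethan-1-one, is irradiated. Wolff rearrangement gives a pyranonyl ketene, which adds (triisopropylsilyloxy)ethyne A6 in a [2+2] step (C5–C6 and C7–C8). The cyclobutenone opens to a dienylketene, and 6π closure forms C4a–C5. The product is phenol A7 with free O5–H and silylated O7.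
- For: every oxygen of A7 is separately addressable and ring A forms under neutral conditions, which would serve any sulfation pattern. On flexibility it is stronger than the chosen route.
- Against: ring A is the simplest part of the target, a symmetric phloroglucinol, and building it from acyclic pieces spends the key step on a problem that does not exist. A5 needs a multistep synthesis of an arylated, oxygenated pyranone acid. γ-Pyranones are themselves photoreactive. The free 5-hydroxyl of A7 would need further protection before sulfation.
- Comparison: clearly longer. The chosen route gives only the one pattern needed, but takes ring A from a commodity phenol and lets symmetry do the regiochemical work.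

Key step: step 10

Assumption: aryl and enol hydrogen sulfates are autocatalytically labile as free acids, so compounds 17 and 18 are to be handled as dipotassium salts; they are written in the neutral bis(hydrogen sulfate) form that the target SMILES shows.

## Route

Step 1
Reactants: 1 3,4-dihydroxybenzaldehyde; 2 allyl bromide
Product: 3 4-(allyloxy)-3-hydroxybenzaldehyde
Conditions: NaHCO3, NaI (cat.), DMF, 40 °C
Reagents that add atoms: none
Why: Williamson ether synthesis; the 4-hydroxyl, para to the formyl group, is much the more acidic, so a weak base forms only its phenoxide and one equivalent of 2 should alkylate there.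

Step 2
Reactants: 3 4-(allyloxy)-3-hydroxybenzaldehyde
Product: 4 4-(allyloxy)-3-(benzyloxy)benzaldehyde
Conditions: BnBr, K2CO3, DMF, rt
Reagents that add atoms: benzyl bromide, BrCc1ccccc1
Why: Williamson benzylation of the remaining phenol; nothing else in 3 is alkylated under these conditions.

Step 3
Reactants: 5 ethyl glycolate; 2 allyl bromide
Product: 6 ethyl 2-(allyloxy)acetate
Conditions: NaH, Bu4NI (cat.), THF, 0 °C → rt
Reagents that add atoms: none
Why: Williamson O-allylation of the primary alkoxide with a reactive allylic halide; low temperature and slow addition keep transesterification of the glycolate down.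

Step 4
Reactants: 6 ethyl 2-(allyloxy)acetate; 4 4-(allyloxy)-3-(benzyloxy)benzaldehyde
Product: 7 ethyl 2-(allyloxy)-3-[4-(allyloxy)-3-(benzyloxy)phenyl]-3-hydroxypropanoate (racemic mixture of syn and anti diastereomers)
Conditions: LiN(iPr)2, THF, −78 °C; then 4, −78 °C; AcOH quench at −78 °C
Reagents that add atoms: none
Why: Glycolate aldol addition; at −78 °C addition to the aldehyde should be much faster than the [2,3]-Wittig shift of the α-allyloxy enolate, and the two new stereocentres need no control because both are erased in steps 5 and 7.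

Step 5
Reactants: 7 ethyl 2-(allyloxy)-3-[4-(allyloxy)-3-(benzyloxy)phenyl]-3-hydroxypropanoate
Product: 8 ethyl 2-(allyloxy)-3-[4-(allyloxy)-3-(benzyloxy)phenyl]-3-oxopropanoate (racemic)
Conditions: Dess–Martin periodinane, CH2Cl2, rt
Reagents that add atoms: none
Why: Dess–Martin oxidation of a benzylic secondary alcohol to the aryl ketone; allyl and benzyl ethers and the ester are inert to the reagent.

Step 6
Reactants: 9 phloroglucinol
Product: 10 3,5-bis(benzyloxy)phenol
Conditions: BnBr (2 equiv), K2CO3, DMF, rt; chromatographic separation from mono- and tribenzyl ethers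
Reagents that add atoms: benzyl bromide, BrCc1ccccc1
Why: Statistical Williamson O-benzylation of a cheap symmetric triol; the dibenzyl ether is the main component at two equivalents of halide, and the under- and over-alkylated ethers are separable.

Step 7
Reactants: 8 ethyl 2-(allyloxy)-3-[4-(allyloxy)-3-(benzyloxy)phenyl]-3-oxopropanoate
Product: 11 ethyl (E)-2-(allyloxy)-3-[4-(allyloxy)-3-(benzyloxy)phenyl]-3-(tosyloxy)prop-2-enoate
Conditions: LiN(SiMe3)2, THF, −78 °C; then Ts2O, −78 → 0 °C
Reagents that add atoms: p-toluenesulfonic anhydride, Cc1ccc(cc1)S(=O)(=O)OS(=O)(=O)c1ccc(C)cc1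
Why: O-Sulfonylation of the β-keto ester enolate (enol tosylate formation); the lithium chelate holds the enolate oxygen cis to the ester, so the tosyloxy group should end up cis to CO2Et, which is the E isomer here, and C-sulfonylation at the fully substituted α-carbon is disfavoured.

Step 8
Reactants: 11 ethyl (E)-2-(allyloxy)-3-[4-(allyloxy)-3-(benzyloxy)phenyl]-3-(tosyloxy)prop-2-enoate; 10 3,5-bis(benzyloxy)phenol
Product: 12 ethyl (E)-2-(allyloxy)-3-[4-(allyloxy)-3-(benzyloxy)phenyl]-3-[3,5-bis(benzyloxy)phenoxy]prop-2-enoate
Conditions: Cs2CO3, DMF, 50 °C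
Reagents that add atoms: none
Why: Nucleophilic vinylic substitution by addition–elimination: the caesium phenoxide adds to the β-carbon of the vinylogous mixed anhydride and tosylate is expelled from the ester enolate, normally with retention of geometry. A minor Z isomer would be carried on, since step 10 can equilibrate the alkene.

Step 9
Reactants: 12 ethyl (E)-2-(allyloxy)-3-[4-(allyloxy)-3-(benzyloxy)phenyl]-3-[3,5-bis(benzyloxy)phenoxy]prop-2-enoate
Product: 13 (E)-2-(allyloxy)-3-[4-(allyloxy)-3-(benzyloxy)phenyl]-3-[3,5-bis(benzyloxy)phenoxy]prop-2-enoic acid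
Conditions: LiOH, THF–MeOH–H2O, 40 °C; then dilute HCl to pH 4 at 0 °C
Reagents that add atoms: lithium hydroxide, [Li+].[OH-]
Why: Saponification of the ethyl ester, as is usual for 3-aryloxycinnamates; cold, mild acidification frees the acid without hydrolysing the enol ether.

Step 10
Reactants: 13 (E)-2-(allyloxy)-3-[4-(allyloxy)-3-(benzyloxy)phenyl]-3-[3,5-bis(benzyloxy)phenoxy]prop-2-enoic acid
Product: 15 3-(allyloxy)-2-[4-(allyloxy)-3-(benzyloxy)phenyl]-5,7-bis(benzyloxy)-4H-chromen-4-one, via mixed trifluoroacetic anhydride 14 (not isolated)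
Conditions: (CF3CO)2O, CH2Cl2, 0 °C → rt
Reagents that add atoms: none
Why: The acid is converted into mixed anhydride 14, which reacts as an acylium-type electrophile conjugated to the enol ether. The carbon of the 3,5-bis(benzyloxy)phenoxy ring ortho to the ether oxygen attacks C4, and loss of a proton from the arenium ion restores aromaticity and gives the γ-pyranone. The closest known reaction type is the acid-mediated cyclisation of 3-aryloxycinnamic acids to flavones, an intramolecular Friedel–Crafts acylation. Ring C closes as a six-membered ring in a 6-exo mode at the acyl carbon, forming C4–C4a. No stereocentre is formed. Regioselectivity on ring A is secured by symmetry: the two ortho carbons are equivalent and the para carbon cannot reach. Attack on ring B would need the other alkene geometry and a strained five-membered indenone closure onto a less activated ring; the E geometry is set in steps 7 and 8, and any Z material should isomerise because the acylium has a ketene–oxocarbenium resonance form with a C2–C3 single bond. The attacked carbon carries three activating oxygens, so activation at or below room temperature should suffice and leave the allyl and benzyl ethers intact.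

Step 11
Reactants: 15 3-(allyloxy)-2-[4-(allyloxy)-3-(benzyloxy)phenyl]-5,7-bis(benzyloxy)-4H-chromen-4-one
Product: 16 5,7-bis(benzyloxy)-2-[3-(benzyloxy)-4-hydroxyphenyl]-3-hydroxy-4H-chromen-4-one
Conditions: Pd(PPh3)4 (zerovalent palladium, 5 mol %), morpholine, THF, rt
Reagents that add atoms: none
Why: Tsuji–Trost deallylation: zerovalent palladium ionises both allyl ethers, since the phenoxide and the flavonol enolate are good leaving groups, and morpholine traps the π-allyl complex; benzyl ethers do not react.

Step 12
Reactants: 16 5,7-bis(benzyloxy)-2-[3-(benzyloxy)-4-hydroxyphenyl]-3-hydroxy-4H-chromen-4-one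
Product: 17 5,7-bis(benzyloxy)-2-[3-(benzyloxy)-4-(sulfooxy)phenyl]-4-oxo-4H-chromen-3-yl hydrogen sulfate
Conditions: SO3·NMe3 (excess), K2CO3, DMF, 60 °C; isolated as dipotassium salt
Reagents that add atoms: sulfur trioxide–trimethylamine complex, C[N+](C)(C)S(=O)(=O)[O-]
Why: O-Sulfation of a phenoxide and of a flavonol enolate by an amine–SO3 complex; the hydroxyls on O3 and O4' are the only free ones, so an excess of reagent should drive both to the sulfate without any selectivity issue.

Step 13
Reactants: 17 5,7-bis(benzyloxy)-2-[3-(benzyloxy)-4-(sulfooxy)phenyl]-4-oxo-4H-chromen-3-yl hydrogen sulfate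
Product: 18 quercetin 3,4'-bissulfate, 2-[3-hydroxy-4-(sulfooxy)phenyl]-5,7-dihydroxy-4-oxo-4H-chromen-3-yl hydrogen sulfate
Conditions: H2 (1 atm), Pd/C (palladium on carbon), MeOH–H2O, rt; dipotassium salt
Reagents that add atoms: none
Why: Hydrogenolysis of the three aryl benzyl ethers under neutral conditions; the sulfate monoester anions are not reduced, and the C2=C3 bond of a flavonol is part of a vinylogous ester that resists hydrogenation at atmospheric pressure.

## Compound list

1 | 3,4-dihydroxybenzaldehyde | O=Cc1ccc(O)c(O)c1 | starting material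
2 | allyl bromide | C=CCBr | starting material
3 | 4-(allyloxy)-3-hydroxybenzaldehyde | O=Cc1ccc(OCC=C)c(O)c1 | intermediate
4 | 4-(allyloxy)-3-(benzyloxy)benzaldehyde | O=Cc1ccc(OCC=C)c(OCc2ccccc2)c1 | intermediate
5 | ethyl glycolate | CCOC(=O)CO | starting material
6 | ethyl 2-(allyloxy)acetate | CCOC(=O)COCC=C | intermediate
7 | ethyl 2-(allyloxy)-3-[4-(allyloxy)-3-(benzyloxy)phenyl]-3-hydroxypropanoate (racemic, syn and anti) | CCOC(=O)C(OCC=C)C(O)c1ccc(OCC=C)c(OCc2ccccc2)c1 | intermediate
8 | ethyl 2-(allyloxy)-3-[4-(allyloxy)-3-(benzyloxy)phenyl]-3-oxopropanoate (racemic) | CCOC(=O)C(OCC=C)C(=O)c1ccc(OCC=C)c(OCc2ccccc2)c1 | intermediate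
9 | phloroglucinol | Oc1cc(O)cc(O)c1 | starting material
10 | 3,5-bis(benzyloxy)phenol | Oc1cc(OCc2ccccc2)cc(OCc2ccccc2)c1 | intermediate
11 | ethyl (E)-2-(allyloxy)-3-[4-(allyloxy)-3-(benzyloxy)phenyl]-3-(tosyloxy)prop-2-enoate | CCOC(=O)/C(OCC=C)=C(\OS(=O)(=O)c1ccc(C)cc1)c1ccc(OCC=C)c(OCc2ccccc2)c1 | intermediate
12 | ethyl (E)-2-(allyloxy)-3-[4-(allyloxy)-3-(benzyloxy)phenyl]-3-[3,5-bis(benzyloxy)phenoxy]prop-2-enoate | CCOC(=O)/C(OCC=C)=C(\Oc1cc(OCc2ccccc2)cc(OCc2ccccc2)c1)c1ccc(OCC=C)c(OCc2ccccc2)c1 | intermediate
13 | (E)-2-(allyloxy)-3-[4-(allyloxy)-3-(benzyloxy)phenyl]-3-[3,5-bis(benzyloxy)phenoxy]prop-2-enoic acid | OC(=O)/C(OCC=C)=C(\Oc1cc(OCc2ccccc2)cc(OCc2ccccc2)c1)c1ccc(OCC=C)c(OCc2ccccc2)c1 | intermediate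
14 | (E)-2-(allyloxy)-3-[4-(allyloxy)-3-(benzyloxy)phenyl]-3-[3,5-bis(benzyloxy)phenoxy]prop-2-enoic trifluoroacetic anhydride | FC(F)(F)C(=O)OC(=O)/C(OCC=C)=C(\Oc1cc(OCc2ccccc2)cc(OCc2ccccc2)c1)c1ccc(OCC=C)c(OCc2ccccc2)c1 | intermediate (not isolated)
15 | 3-(allyloxy)-2-[4-(allyloxy)-3-(benzyloxy)phenyl]-5,7-bis(benzyloxy)-4H-chromen-4-one | O=c1c(OCC=C)c(-c2ccc(OCC=C)c(OCc3ccccc3)c2)oc2cc(OCc3ccccc3)cc(OCc3ccccc3)c12 | intermediate
16 | 5,7-bis(benzyloxy)-2-[3-(benzyloxy)-4-hydroxyphenyl]-3-hydroxy-4H-chromen-4-one | O=c1c(O)c(-c2ccc(O)c(OCc3ccccc3)c2)oc2cc(OCc3ccccc3)cc(OCc3ccccc3)c12 | intermediate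
17 | 5,7-bis(benzyloxy)-2-[3-(benzyloxy)-4-(sulfooxy)phenyl]-4-oxo-4H-chromen-3-yl hydrogen sulfate | O=c1c(OS(=O)(=O)O)c(-c2ccc(OS(=O)(=O)O)c(OCc3ccccc3)c2)oc2cc(OCc3ccccc3)cc(OCc3ccccc3)c12 | intermediate
18 | quercetin 3,4'-bissulfate | O=c1c(OS(=O)(=O)O)c(-c2ccc(OS(=O)(=O)O)c(O)c2)oc2cc(O)cc(O)c12 | target

## Step count and least certain steps

Total: 13 steps. Longest linear sequence: 11 steps (1, 2, 4, 5, 7, 8, 9, 10, 11, 12, 13) from 3,4-dihydroxybenzaldehyde 1. Steps 3 and 6 are side branches.

**Step 10 (key step).**
- Risk: the activated acid is an acyl-substituted allyl vinyl ether, so an acid-accelerated [3,3] shift of the O3 allyl group onto C2 could compete with ring closure. Trifluoroacetylation of the electron-rich ring A by the anhydride, slow benzyl ether cleavage by the acid set free, and incomplete isomerisation of any Z material are further ways to lose substrate.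
- Fallback: the same C4–C4a bond is closed by an anion instead of a cation (Parham cyclisation). Phenol 10 would be brominated ortho to the hydroxyl with N-bromosuccinimide and catalytic diisopropylamine in CH2Cl2 to give 2-bromo-3,5-bis(benzyloxy)phenol F1. Its caesium salt would displace the tosylate of 11 as in step 8 to give ethyl (E)-2-(allyloxy)-3-[4-(allyloxy)-3-(benzyloxy)phenyl]-3-[2-bromo-3,5-bis(benzyloxy)phenoxy]prop-2-enoate F2. Bromine–lithium exchange with n-BuLi in THF at −100 °C would then let the aryllithium attack the neighbouring ester and expel ethoxide, and the route is rejoined at flavone 15 without any acid.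

**Step 8.**
- Risk: the acceptor is tetrasubstituted and captodative, because the α-allyloxy group and the para-oxygenated ring B both feed electron density to the β-carbon, so addition may be slow. Attack of the phenoxide at sulfur (sulfonyl transfer back to the enolate of 8) or, on stronger heating, a thermal Claisen shift of the allyl vinyl ether could then take over.
- Fallback: the aryl enol ether is made on an acceptor without the α-oxygen, and O3 is introduced after ring closure.
  - Aldehyde 4 would be converted with CBr4 and PPh3 into 1-(allyloxy)-2-(benzyloxy)-4-(2,2-dibromovinyl)benzene F3.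
  - Treatment with n-BuLi and then ethyl chloroformate would give ethyl 3-[4-(allyloxy)-3-(benzyloxy)phenyl]prop-2-ynoate F4.
  - Anti oxa-Michael addition of phenol 10 (K2CO3, DMF) would give ethyl (Z)-3-[4-(allyloxy)-3-(benzyloxy)phenyl]-3-[3,5-bis(benzyloxy)phenoxy]prop-2-enoate F5.
  - Saponification with LiOH would give (Z)-3-[4-(allyloxy)-3-(benzyloxy)phenyl]-3-[3,5-bis(benzyloxy)phenoxy]prop-2-enoic acid F6.
  - Trifluoroacetic anhydride would close it to 2-[4-(allyloxy)-3-(benzyloxy)phenyl]-5,7-bis(benzyloxy)-4H-chromen-4-one F7.
  - Lithiation at C3 with LiN(iPr)2 at −78 °C, borylation with B(OMe)3 and oxidation with H2O2 in AcOH would give 2-[4-(allyloxy)-3-(benzyloxy)phenyl]-5,7-bis(benzyloxy)-3-hydroxy-4H-chromen-4-one F8.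
  - Deallylation with Pd(PPh3)4 and morpholine rejoins the route at diol 16.

**Step 12.**
- Risk: sulfation at the hydrogen-bonded, flanked O3 hydroxyl may stop short, and a mixture of mono- and bis-sulfate salts would be hard to separate. The enol sulfate may also hydrolyse during isolation.
- Fallback: the sulfates are introduced as neutral diesters. Diol 16 would be treated with 2,2,2-trichloroethyl chlorosulfate, Et3N and DMAP in THF to give 5,7-bis(benzyloxy)-2-{3-(benzyloxy)-4-[(2,2,2-trichloroethoxy)sulfonyloxy]phenyl}-4-oxo-4H-chromen-3-yl 2,2,2-trichloroethyl sulfate F9, which can be purified on silica. Reductive removal of the trichloroethyl groups with Zn and HCO2NH4 in MeOH rejoins the route at 17.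

**Step 6.**
- Risk: over- and under-alkylation and C-benzylation of the ambident phloroglucinol anion may leave little of the dibenzyl ether.
- Fallback: phloroglucinol 9 would be acetylated (Ac2O, pyridine) to benzene-1,3,5-triyl triacetate F10. Deacetylation–benzylation in one flask (NaH, BnCl, DMF, a little water) avoids the free polyphenoxide and gives 1,3,5-tris(benzyloxy)benzene F11. Removal of one benzyl group with NaSEt in hot DMF returns phenol 10.

## Further compounds

F1 | step 10 | 2-bromo-3,5-bis(benzyloxy)phenol | Oc1cc(OCc2ccccc2)cc(OCc2ccccc2)c1Br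
F2 | step 10 | ethyl (E)-2-(allyloxy)-3-[4-(allyloxy)-3-(benzyloxy)phenyl]-3-[2-bromo-3,5-bis(benzyloxy)phenoxy]prop-2-enoate | CCOC(=O)/C(OCC=C)=C(\Oc1cc(OCc2ccccc2)cc(OCc2ccccc2)c1Br)c1ccc(OCC=C)c(OCc2ccccc2)c1
F3 | step 8 | 1-(allyloxy)-2-(benzyloxy)-4-(2,2-dibromovinyl)benzene | BrC(Br)=Cc1ccc(OCC=C)c(OCc2ccccc2)c1
F4 | step 8 | ethyl 3-[4-(allyloxy)-3-(benzyloxy)phenyl]prop-2-ynoate | CCOC(=O)C#Cc1ccc(OCC=C)c(OCc2ccccc2)c1
F5 | step 8 | ethyl (Z)-3-[4-(allyloxy)-3-(benzyloxy)phenyl]-3-[3,5-bis(benzyloxy)phenoxy]prop-2-enoate | CCOC(=O)/C=C(\Oc1cc(OCc2ccccc2)cc(OCc2ccccc2)c1)c1ccc(OCC=C)c(OCc2ccccc2)c1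
F6 | step 8 | (Z)-3-[4-(allyloxy)-3-(benzyloxy)phenyl]-3-[3,5-bis(benzyloxy)phenoxy]prop-2-enoic acid | OC(=O)/C=C(\Oc1cc(OCc2ccccc2)cc(OCc2ccccc2)c1)c1ccc(OCC=C)c(OCc2ccccc2)c1
F7 | step 8 | 2-[4-(allyloxy)-3-(benzyloxy)phenyl]-5,7-bis(benzyloxy)-4H-chromen-4-one | O=c1cc(-c2ccc(OCC=C)c(OCc3ccccc3)c2)oc2cc(OCc3ccccc3)cc(OCc3ccccc3)c12
F8 | step 8 | 2-[4-(allyloxy)-3-(benzyloxy)phenyl]-5,7-bis(benzyloxy)-3-hydroxy-4H-chromen-4-one | O=c1c(O)c(-c2ccc(OCC=C)c(OCc3ccccc3)c2)oc2cc(OCc3ccccc3)cc(OCc3ccccc3)c12
F9 | step 12 | 5,7-bis(benzyloxy)-2-{3-(benzyloxy)-4-[(2,2,2-trichloroethoxy)sulfonyloxy]phenyl}-4-oxo-4H-chromen-3-yl 2,2,2-trichloroethyl sulfate | O=c1c(OS(=O)(=O)OCC(Cl)(Cl)Cl)c(-c2ccc(OS(=O)(=O)OCC(Cl)(Cl)Cl)c(OCc3ccccc3)c2)oc2cc(OCc3ccccc3)cc(OCc3ccccc3)c12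
F10 | step 6 | benzene-1,3,5-triyl triacetate | CC(=O)Oc1cc(OC(C)=O)cc(OC(C)=O)c1
F11 | step 6 | 1,3,5-tris(benzyloxy)benzene | c1ccc(COc2cc(OCc3ccccc3)cc(OCc3ccccc3)c2)cc1
A1 | alternative 1 | 3-[3-(benzyloxy)-4-(triisopropylsilyloxy)phenyl]-1-[2,4,6-tris(benzyloxy)phenyl]prop-2-yn-1-one | O=C(C#Cc1ccc(O[Si](C(C)C)(C(C)C)C(C)C)c(OCc2ccccc2)c1)c1c(OCc2ccccc2)cc(OCc2ccccc2)cc1OCc1ccccc1
A2 | alternative 1 | 5,7-bis(benzyloxy)-2-[3-(benzyloxy)-4-(triisopropylsilyloxy)phenyl]-3-iodo-4H-chromen-4-one | O=c1c(I)c(-c2ccc(O[Si](C(C)C)(C(C)C)C(C)C)c(OCc3ccccc3)c2)oc2cc(OCc3ccccc3)cc(OCc3ccccc3)c12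
A3 | alternative 2 | 2-[3-(benzyloxy)-4-(methoxymethoxy)phenyl]-2-[3,5-bis(benzyloxy)-2-formylphenoxy]acetaldehyde (racemic) | O=CC(Oc1cc(OCc2ccccc2)cc(OCc2ccccc2)c1C=O)c1ccc(OCOC)c(OCc2ccccc2)c1
A4 | alternative 2 | 2,3-trans-3,4-cis-5,7-bis(benzyloxy)-2-[3-(benzyloxy)-4-(methoxymethoxy)phenyl]chromane-3,4-diol (racemic, relative configuration drawn) | O[C@H]1c2c(OCc3ccccc3)cc(OCc3ccccc3)cc2O[C@H](c2ccc(OCOC)c(OCc3ccccc3)c2)[C@H]1O
A5 | alternative 3 | 2-diazo-1-{6-[3-(benzyloxy)-4-(methoxymethoxy)phenyl]-5-(methoxymethoxy)-4-oxo-4H-pyran-2-yl}ethan-1-one | [N-]=[N+]=CC(=O)c1cc(=O)c(OCOC)c(-c2ccc(OCOC)c(OCc3ccccc3)c2)o1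
A6 | alternative 3 | (triisopropylsilyloxy)ethyne | C#CO[Si](C(C)C)(C(C)C)C(C)C
A7 | alternative 3 | 2-[3-(benzyloxy)-4-(methoxymethoxy)phenyl]-5-hydroxy-3-(methoxymethoxy)-7-(triisopropylsilyloxy)-4H-chromen-4-one | O=c1c(OCOC)c(-c2ccc(OCOC)c(OCc3ccccc3)c2)oc2cc(O[Si](C(C)C)(C(C)C)C(C)C)cc(O)c12
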